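A small charge of free catalyst, 2 mol% on the starting material, makes product here by a cycle. Starting material binds free catalyst to give catalyst intermediate A, reagent joins to give catalyst intermediate B, by-product leaves to give catalyst intermediate C, and product leaves to free the catalyst. Beside the cycle, protic impurity quenches starting material.

| flask | starting material | reagent | protic impurity | free catalyst | remark |
|---|---|---|---|---|---|
| teal | 0.010 M | 0.50 equiv | 3 mM | 1 mol% | run made earlier |
| grey | 0.010 M | 0.50 equiv | 3 mM | 4 mol% | run made earlier |
| ochre | 0.015 M | 0.50 equiv | 3 mM | 2 mol% | run made earlier |
| flask | 0.010 M | 0.500 equiv | 3.00 mM | 2 mol% |  |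

- teal (time / h: product / %, starting material / %): 0.250: 1.1, 89.4; 0.500: 3.5, 84.2; 1.33: 9.0, 69.7; 3.00: 20.1, 54.1
- grey (time / h: product / %, starting material / %): 0.833: 20.4, 60.3; 1.50: 32.5, 45.0; 2.50: 39.4, 31.8; 3.00: 45.1, 28.7
- ochre (time / h: product / %, starting material / %): 0.250: 5.2, 87.0; 0.500: 9.3, 78.1; 1.33: 24.9, 57.5; 3.00: 39.1, 40.0

(readings scatter by 1 percentage point)

- reactions considered so far: starting material + free catalyst <-> catalyst intermediate A; reagent + catalyst intermediate A <-> catalyst intermediate B; catalyst intermediate B <-> by-product + catalyst intermediate C; catalyst intermediate C <-> free catalyst + product; starting material + protic impurity -> quenched substrate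
- what is bound to the catalyst counts as converted

- factor on the rate of making product when 30% of the starting material are converted if reagent is charged twice over
- factor on the rate when 30% of the starting material are converted if free catalyst is charged at 0.4 mol% instead

The reckoning here assumes that starting material binds quickly and strongly, so the catalyst waits as catalyst intermediate A, the resting state, and the rate follows catalyst charged times reagent left. Reagent is the limiting reagent at 0.500 equiv, so each part of product takes two parts of reagent on this scale, and the mean reagent left over a run is about one minus the product fraction. Teal's 20.1% at 3.00 h on 1 mol% then gives 8.39 /h. Ochre has another loading and 1.50 times teal's reagent charge, and its 24.9% at 1.33 h on 2 mol%, scaled down by that factor, gives 8.31 /h. Two different runs agree, so their mean 8.35 /h is trusted as the turnover at full reagent: product per hour per catalyst charged, with reagent at this flask's full charge.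

Conversion is product plus the gap that teal shows between the charge and starting material plus product. Taking the mean of teal's gaps at 0.500 h and 1.33 h, corrected for bound catalyst, this flask is reckoned to hold 12.2% product at 30%, so the reckoning leaves 75.6% of its reagent and a rate of 0.126 /h of the charge. Doubled reagent, taken to reach 30% near 0.500 h and so given teal's gap of that time, is reckoned at 16.7% product, which gives a factor of 2.20. At 0.4 mol%, taken to reach 30% between 1.33 h and 3.00 h and so given the mean of teal's gaps at those times, a reckoned 7.05% product leaves 85.9% of the reagent, which gives 0.227.

The forecast says 1.8 (1.4 to 2.2) and 0.23 (0.19 to 0.28), on the grounds: “Rate is nearly zero order in starting material, but close to first order in reagent”. Its doubling factor is lower than the one reckoned here, and its catalyst factor is about the same.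

The flask gives 1.84 and 0.227.

    starting material + free catalyst ⇌ catalyst intermediate A (K = 7700 /M, k = 4.10 /M/s)
    reagent + catalyst intermediate A ⇌ catalyst intermediate B (K = 290 /M, k = 0.620 /M/s)
    catalyst intermediate B ⇌ by-product + catalyst intermediate C (K = 0.110 M, k = 0.0160 /s)
    catalyst intermediate C ⇌ free catalyst + product (K = 0.0670 M, k = 1.50 /s)
    starting material + protic impurity → quenched substrate (k = 0.0320 /M/s)

The doubled factor falls below the reckoned 2.20, and at 1.25 h this flask holds 9.51% of its catalyst as catalyst intermediate B beside 82.5% as catalyst intermediate A. The flask reaches 30% at 0.848 h, making product at 0.123 /h of the charge. Dividing by loading and 8.35 /h reads 73.9% of the reagent left, between the 92.5% at 0.250 h and the 67.1% at 1.25 h. The same division on the 0.4 mol% flask reads 83.8% of its reagent left.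

The runs stem from a simulated flask with made-up constants, noise included.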